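**Plan**
- Retrosynthetic cuts, in order: the pyran O–CMe2 bond on ring B (last ring, closed by oxa-6π electrocyclisation of an ortho-quinone methide); the C4'–vinyl bond (Heck coupling at a C4 bromide); the pyranone O1–C2 and C3–OH bonds (oxidative chalcone cyclisation); the chalcone Cα=Cβ bond (crossed aldol); the two aryl–prenyl bonds at C6 and C8 (C-alkylation of phloroacetophenone).
- Forward order: prenylate ring A; arm the ring-B aldehyde with a C5 carbinol chain; join the halves as a chalcone; close the pyranone ring (flavonol); close the 2,2-dimethyl-2H-pyran last, in the same acid operation that frees all hydroxyls.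
- Enabling feature: on ring B the pyran oxygen sits on C3' and the pyran C4 on the adjacent C4'. The 2H-pyran is therefore the valence isomer of the ortho-quinone methide O=C3'–C4'=CH–CH=CMe2, which a C4' allylic carbinol gives on ionisation. C6 and C8 of ring A each lie between two phenolic oxygens, which allows direct C-prenylation.
- Stereochemistry: the target has no stereocentre, so nothing needs to be set; the only transient stereocentres (step 6) are removed by oxidation in the same flask.

Key step: step 7

Remark: the target is achiral (no stereocentre or axis; the ring olefin can only be cis), so "single enantiomer" calls for no asymmetric step.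

**Step 1**
Reactants: 1 4-bromo-3-hydroxybenzaldehyde
Product: 2 4-bromo-3-(methoxymethoxy)benzaldehyde
Conditions: MOMCl, i-Pr2NEt, CH2Cl2, 0 °C to rt
Reagents that add atoms: chloromethyl methyl ether (MOMCl), COCCl
Why: Phenol O-alkylation (Williamson-type acetal formation under amine base) masks the only acidic site so that the Heck and aldol steps run on a neutral arene; aldehyde and bromide are untouched.

**Step 2**
Reactants: 2 4-bromo-3-(methoxymethoxy)benzaldehyde; 3 2-methylbut-3-en-2-ol
Product: 4 4-[(E)-3-hydroxy-3-methylbut-1-en-1-yl]-3-(methoxymethoxy)benzaldehyde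
Conditions: Pd(OAc)2 (cat.), P(o-tol)3, Et3N, DMF, 100 °C
Reagents that add atoms: none
Why: Mizoroki–Heck reaction: oxidative addition into the C–Br bond para to the formyl group, insertion at the unsubstituted alkene terminus and syn β-hydride elimination toward the aryl side (the carbinol carbon has no hydrogen) should give only the E-styrene.

**Step 3**
Reactants: 5 1-(2,4,6-trihydroxyphenyl)ethan-1-one (phloroacetophenone); 6 1-bromo-3-methylbut-2-ene (prenyl bromide, about 2.2 equiv)
Product: 7 1-[2,4,6-trihydroxy-3,5-bis(3-methylbut-2-en-1-yl)phenyl]ethan-1-one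
Conditions: 10% aq. KOH, 0 °C to rt
Reagents that add atoms: none
Why: C-alkylation of an ambident phloroglucinol phenoxide by an allylic bromide in water, where hydrogen bonding to oxygen favours attack through carbon, should occur at the two equivalent ring carbons that each lie between two oxygens.

**Step 4**
Reactants: 7 1-[2,4,6-trihydroxy-3,5-bis(3-methylbut-2-en-1-yl)phenyl]ethan-1-one
Product: 8 1-[2-hydroxy-4,6-bis(methoxymethoxy)-3,5-bis(3-methylbut-2-en-1-yl)phenyl]ethan-1-one
Conditions: MOMCl (2.2 equiv), i-Pr2NEt, CH2Cl2, 0 °C to rt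
Reagents that add atoms: chloromethyl methyl ether (MOMCl), COCCl
Why: Selective acetalisation (MOM protection): the para hydroxyl and one ortho hydroxyl should react, while the second ortho hydroxyl, held in a hydrogen bond to the ketone, stays free as the later ring closure requires.

**Step 5**
Reactants: 8 1-[2-hydroxy-4,6-bis(methoxymethoxy)-3,5-bis(3-methylbut-2-en-1-yl)phenyl]ethan-1-one; 4 4-[(E)-3-hydroxy-3-methylbut-1-en-1-yl]-3-(methoxymethoxy)benzaldehyde
Product: 9 (E)-1-[2-hydroxy-4,6-bis(methoxymethoxy)-3,5-bis(3-methylbut-2-en-1-yl)phenyl]-3-{4-[(E)-3-hydroxy-3-methylbut-1-en-1-yl]-3-(methoxymethoxy)phenyl}prop-2-en-1-one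
Conditions: KOH (excess), EtOH–H2O, rt
Reagents that add atoms: none
Why: Claisen–Schmidt (crossed aldol) condensation of the methyl ketone enolate with the non-enolisable aldehyde, then E1cB dehydration, should give the thermodynamically favoured E-enone; acetals, carbinol and alkenes are inert to hydroxide.

**Step 6**
Reactants: 9 (E)-1-[2-hydroxy-4,6-bis(methoxymethoxy)-3,5-bis(3-methylbut-2-en-1-yl)phenyl]-3-{4-[(E)-3-hydroxy-3-methylbut-1-en-1-yl]-3-(methoxymethoxy)phenyl}prop-2-en-1-one
Product: 11 3-hydroxy-2-{4-[(E)-3-hydroxy-3-methylbut-1-en-1-yl]-3-(methoxymethoxy)phenyl}-5,7-bis(methoxymethoxy)-6,8-bis(3-methylbut-2-en-1-yl)-4H-chromen-4-one, via trans-dihydroflavonol 10 (not isolated)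
Conditions: 30% H2O2, aq. NaOH, MeOH–THF, 0 °C to rt
Reagents that add atoms: hydrogen peroxide, OO
Why: Algar–Flynn–Oyamada oxidation: oxa-Michael closure of the phenoxide onto the enone with capture of the enolate by hydrogen peroxide should give the racemic trans-dihydroflavonol 10, which alkaline peroxide dehydrogenates to the flavonol so that its two stereocentres vanish, while nucleophilic hydroperoxide leaves the electron-rich prenyl and styrene double bonds alone.

**Step 7**
Reactants: 11 3-hydroxy-2-{4-[(E)-3-hydroxy-3-methylbut-1-en-1-yl]-3-(methoxymethoxy)phenyl}-5,7-bis(methoxymethoxy)-6,8-bis(3-methylbut-2-en-1-yl)-4H-chromen-4-one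
Product: 14 target, via MOM-free allylic alcohol 12 (not isolated), via o-quinone methide 13 (not isolated)
Conditions: 3 M aq. HCl, MeOH–THF, rt to 40 °C, high dilution, Ar
Reagents that add atoms: none
Why: Acid should transacetalise the three MOM groups to dimethoxymethane, giving 12, and ionise the tertiary aryl-conjugated allylic carbinol to a 1-aryl-3,3-dimethylallyl cation, whose o-hydroxybenzyl resonance form loses the C3'–OH proton to give the dearomatised (Z)-o-quinone methide 13 (the E geometry of the former styrene bond is irrelevant, because that bond is single in 13 and the aryl–CH bond rotates in the cation). 13 should then close the pyran by thermal disrotatory oxa-6π electrocyclisation between O3' and the CMe2 terminus (formally 6-endo capture of the allyl cation by the phenol oxygen), which re-aromatises ring B and makes the sequence irreversible. The closest known reaction type is the acid-promoted cyclodehydration of o-hydroxycinnamyl-type allylic alcohols to 2,2-dimethyl-2H-chromenes through o-quinone methides, as applied after coumarins or salicylaldehydes are treated with methyl or isobutenyl organometallics. No stereocentre is created and the ring olefin can only be cis. Regioselectivity (fusion across C3'–C4', not C2'–C3') needs no control because the carbon chain was fixed on C4' by the bromine of 1, and the 3-, 5- and 7-hydroxyls are too remote to reach the cation. The chemoselectivity needed, ionisation of the carbinol without acid-induced addition of the freed 5- and 7-hydroxyls across the neighbouring prenyl double bonds, rests on SN1 ionisation of a tertiary conjugated allylic alcohol being far easier than protonation of an isolated trisubstituted alkene, helped by low temperature and dilution.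

**Compound list**
1 | 4-bromo-3-hydroxybenzaldehyde | O=Cc1ccc(Br)c(O)c1 | starting material
2 | 4-bromo-3-(methoxymethoxy)benzaldehyde | COCOc1cc(C=O)ccc1Br | intermediate
3 | 2-methylbut-3-en-2-ol | C=CC(C)(C)O | starting material
4 | 4-[(E)-3-hydroxy-3-methylbut-1-en-1-yl]-3-(methoxymethoxy)benzaldehyde | COCOc1cc(C=O)ccc1/C=C/C(C)(C)O | intermediate
5 | 1-(2,4,6-trihydroxyphenyl)ethan-1-one (phloroacetophenone) | CC(=O)c1c(O)cc(O)cc1O | starting material
6 | 1-bromo-3-methylbut-2-ene (prenyl bromide) | CC(C)=CCBr | starting material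
7 | 1-[2,4,6-trihydroxy-3,5-bis(3-methylbut-2-en-1-yl)phenyl]ethan-1-one | CC(=O)c1c(O)c(CC=C(C)C)c(O)c(CC=C(C)C)c1O | intermediate
8 | 1-[2-hydroxy-4,6-bis(methoxymethoxy)-3,5-bis(3-methylbut-2-en-1-yl)phenyl]ethan-1-one | CC(=O)c1c(O)c(CC=C(C)C)c(OCOC)c(CC=C(C)C)c1OCOC | intermediate
9 | (E)-1-[2-hydroxy-4,6-bis(methoxymethoxy)-3,5-bis(3-methylbut-2-en-1-yl)phenyl]-3-{4-[(E)-3-hydroxy-3-methylbut-1-en-1-yl]-3-(methoxymethoxy)phenyl}prop-2-en-1-one | CC(C)=CCc1c(O)c(C(=O)/C=C/c2ccc(/C=C/C(C)(C)O)c(OCOC)c2)c(OCOC)c(CC=C(C)C)c1OCOC | intermediate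
10 | rac-(2R,3R)-3-hydroxy-2-{4-[(E)-3-hydroxy-3-methylbut-1-en-1-yl]-3-(methoxymethoxy)phenyl}-5,7-bis(methoxymethoxy)-6,8-bis(3-methylbut-2-en-1-yl)-2,3-dihydro-4H-chromen-4-one (trans-dihydroflavonol, racemic, one enantiomer drawn) | CC(C)(O)/C=C/c1ccc(cc1OCOC)[C@@H]2[C@H](C(=O)c3c(OCOC)c(CC=C(C)C)c(OCOC)c(CC=C(C)C)c3O2)O | intermediate (not isolated)
11 | 3-hydroxy-2-{4-[(E)-3-hydroxy-3-methylbut-1-en-1-yl]-3-(methoxymethoxy)phenyl}-5,7-bis(methoxymethoxy)-6,8-bis(3-methylbut-2-en-1-yl)-4H-chromen-4-one | CC(C)=CCc1c(OCOC)c(CC=C(C)C)c2oc(-c3ccc(/C=C/C(C)(C)O)c(OCOC)c3)c(O)c(=O)c2c1OCOC | intermediate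
12 | 3,5,7-trihydroxy-2-{3-hydroxy-4-[(E)-3-hydroxy-3-methylbut-1-en-1-yl]phenyl}-6,8-bis(3-methylbut-2-en-1-yl)-4H-chromen-4-one | CC(C)=CCc1c(O)c(CC=C(C)C)c2oc(-c3ccc(/C=C/C(C)(C)O)c(O)c3)c(O)c(=O)c2c1O | intermediate (not isolated)
13 | 3,5,7-trihydroxy-2-[(4Z)-4-(3-methylbut-2-en-1-ylidene)-3-oxocyclohexa-1,5-dien-1-yl]-6,8-bis(3-methylbut-2-en-1-yl)-4H-chromen-4-one (o-quinone methide) | CC(C)=CCc1c(O)c(CC=C(C)C)c2oc(C3=CC(=O)/C(=C\C=C(C)C)C=C3)c(O)c(=O)c2c1O | intermediate (not isolated)
14 | 2-(2,2-dimethyl-2H-chromen-7-yl)-3,5,7-trihydroxy-6,8-bis(3-methylbut-2-en-1-yl)-4H-chromen-4-one | CC(C)=CCc1c(O)c(CC=C(C)C)c2oc(-c3ccc4c(c3)OC(C)(C)C=C4)c(O)c(=O)c2c1O | target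

**Totals**
Total step count: 7. Longest linear sequence: 5 steps (steps 3, 4, 5, 6, 7 from 5; equally steps 1, 2, 5, 6, 7 from 1).

**Steps most likely to fail**

1. Step 7. What may go wrong: the allyl cation is diverted (proton loss to the 1,3-diene, oligomerisation) before the C3' phenol is unmasked, or the freed 5- and 7-hydroxyls add across the neighbouring prenyl double bonds under acid (chroman formation). The fallback closes the pyran under neutral conditions by a different mechanism while ring A is still protected. It sets out from 8, which is condensed (KOH, EtOH–H2O) with 3-[(2-methylbut-3-yn-2-yl)oxy]benzaldehyde F1, made in one step from commercial 3-hydroxybenzaldehyde and 3-chloro-3-methylbut-1-yne (CuCl2 cat., DBU, MeCN, 0 °C). This should give the chalcone (E)-1-[2-hydroxy-4,6-bis(methoxymethoxy)-3,5-bis(3-methylbut-2-en-1-yl)phenyl]-3-{3-[(2-methylbut-3-yn-2-yl)oxy]phenyl}prop-2-en-1-one F2. Alkaline H2O2 as in step 6 should convert it into the flavonol 3-hydroxy-5,7-bis(methoxymethoxy)-6,8-bis(3-methylbut-2-en-1-yl)-2-{3-[(2-methylbut-3-yn-2-yl)oxy]phenyl}-4H-chromen-4-one F3. Cationic gold(I)-catalysed 6-endo-dig hydroarylation of the aryl propargyl ether ([JohnPhosAu(NCMe)]SbF6, CH2Cl2, rt) should then close the pyran at the less hindered C4' to give 2-(2,2-dimethyl-2H-chromen-7-yl)-3-hydroxy-5,7-bis(methoxymethoxy)-6,8-bis(3-methylbut-2-en-1-yl)-4H-chromen-4-one F4; any isomer from closure at C2' would be removed by chromatography. A short treatment with HCl in MeOH, which now only cleaves acetals, comes back to the route at 14.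

2. Step 6. What may go wrong: after oxidation of the enone the phenoxide closes 5-exo at the α-carbon (the aurone pathway), which the 6'-alkoxy group favours. The fallback separates ring closure from oxidation. It sets out from 9, which NaOAc in refluxing EtOH should cyclise without oxidant to the flavanone rac-2-{4-[(E)-3-hydroxy-3-methylbut-1-en-1-yl]-3-(methoxymethoxy)phenyl}-5,7-bis(methoxymethoxy)-6,8-bis(3-methylbut-2-en-1-yl)-2,3-dihydro-4H-chromen-4-one F5. Its kinetic lithium enolate (LiHMDS, THF, −78 °C, excess to cover the carbinol) is hydroxylated with 2-(phenylsulfonyl)-3-phenyloxaziridine anti to the aryl group, to give the trans-dihydroflavonol 10, now isolated. Dehydrogenation of 10 with aq. NaOH/H2O2 in MeOH at 0 °C comes back to the route at 11.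

3. Step 3. What may go wrong: alkylation at oxygen and geminal, dearomatising double alkylation at one carbon compete with the desired 3,5-di-C-alkylation. The fallback replaces phenoxide alkylation by cross-coupling. It sets out from 5, which N-iodosuccinimide (2 equiv, MeCN, 0 °C) should convert into 1-(2,4,6-trihydroxy-3,5-diiodophenyl)ethan-1-one F6. MOMCl/i-Pr2NEt then gives 1-[2-hydroxy-3,5-diiodo-4,6-bis(methoxymethoxy)phenyl]ethan-1-one F7. A double Stille coupling with tributyl(3-methylbut-2-en-1-yl)stannane (Pd(PPh3)4, DMF, 90 °C) comes back to the route at 8.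

**Further compounds**
F1 | step 7 | 3-[(2-methylbut-3-yn-2-yl)oxy]benzaldehyde | C#CC(C)(C)Oc1cccc(C=O)c1
F2 | step 7 | (E)-1-[2-hydroxy-4,6-bis(methoxymethoxy)-3,5-bis(3-methylbut-2-en-1-yl)phenyl]-3-{3-[(2-methylbut-3-yn-2-yl)oxy]phenyl}prop-2-en-1-one | CC(C)=CCc1c(O)c(C(=O)/C=C/c2cccc(OC(C)(C)C#C)c2)c(OCOC)c(CC=C(C)C)c1OCOC
F3 | step 7 | 3-hydroxy-5,7-bis(methoxymethoxy)-6,8-bis(3-methylbut-2-en-1-yl)-2-{3-[(2-methylbut-3-yn-2-yl)oxy]phenyl}-4H-chromen-4-one | CC(C)=CCc1c(OCOC)c(CC=C(C)C)c2oc(-c3cccc(OC(C)(C)C#C)c3)c(O)c(=O)c2c1OCOC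
F4 | step 7 | 2-(2,2-dimethyl-2H-chromen-7-yl)-3-hydroxy-5,7-bis(methoxymethoxy)-6,8-bis(3-methylbut-2-en-1-yl)-4H-chromen-4-one | CC(C)=CCc1c(OCOC)c(CC=C(C)C)c2oc(-c3ccc4c(c3)OC(C)(C)C=C4)c(O)c(=O)c2c1OCOC
F5 | step 6 | rac-(2S)-2-{4-[(E)-3-hydroxy-3-methylbut-1-en-1-yl]-3-(methoxymethoxy)phenyl}-5,7-bis(methoxymethoxy)-6,8-bis(3-methylbut-2-en-1-yl)-2,3-dihydro-4H-chromen-4-one (racemic, one enantiomer drawn) | CC(C)(O)/C=C/c1ccc(cc1OCOC)[C@@H]2CC(=O)c3c(OCOC)c(CC=C(C)C)c(OCOC)c(CC=C(C)C)c3O2
F6 | step 3 | 1-(2,4,6-trihydroxy-3,5-diiodophenyl)ethan-1-one | CC(=O)c1c(O)c(I)c(O)c(I)c1O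
F7 | step 3 | 1-[2-hydroxy-3,5-diiodo-4,6-bis(methoxymethoxy)phenyl]ethan-1-one | CC(=O)c1c(O)c(I)c(OCOC)c(I)c1OCOC
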